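**Strategy.** The single stereocentre, C3 of the heptenyl chain, is benzylic to ring A between the C2' and C4' hydroxyls and allylic to the C1=C2 styrene. Everything rests on making its C3–H bond last: a Myers allylic diazene retro-ene (reductive 1,3-transposition) moves hydrogen suprafacially from nitrogen at C1 to C3 while the alkene shifts from C2=C3 to C1=C2, setting the configuration and the E-styrene in one operation. The precursor is a (Z)-1,3-diarylallyl alcohol whose C1 carbinol comes from ketone reduction and whose alkene geometry is inherited from a Pechmann coumarin: its C4, C3 and C2 become C3, C2 and C1 of the chain.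

Key step: step 8

Remark: the SMILES fixes C3 of the heptenyl chain as (R); chain atoms are numbered C1 (styrene carbon on the 4-hydroxyphenyl ring) to C7, ring A is the phloroglucinol ring, and 5-(4-hydroxyphenyl)pentanoic acid is assumed to be purchasable.

Step 1
Reactants: 1 5-(4-hydroxyphenyl)pentanoic acid
Product: 3 ethyl 7-(4-hydroxyphenyl)-3-oxoheptanoate, via acyl imidazolide 2 (not isolated)
Conditions: CDI (1,1'-carbonyldiimidazole, 1.05 equiv), THF, 23 °C; then LiCH2CO2Et (from EtOAc and LiN(SiMe3)2, 3.3 equiv), THF, −78 °C; aq. HCl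
Reagents that add atoms: ethyl acetate, CCOC(C)=O
Why: Crossed Claisen condensation, in which the lithium enolate of ethyl acetate is C-acylated by the acyl imidazolide, should give the β-keto ester, the phenoxide and the product enolate only consuming base.

Step 2
Reactants: 3 ethyl 7-(4-hydroxyphenyl)-3-oxoheptanoate; 4 phloroglucinol
Product: 5 5,7-dihydroxy-4-[4-(4-hydroxyphenyl)butyl]-2H-chromen-2-one
Conditions: CF3CO2H, 23 → 60 °C
Reagents that add atoms: none
Why: Pechmann condensation, in which phloroglucinol is far more nucleophilic than the 4-alkylphenol ring and its three equivalent positions allow only one coumarin, with the chain at C4.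

Step 3
Reactants: 5 5,7-dihydroxy-4-[4-(4-hydroxyphenyl)butyl]-2H-chromen-2-one
Product: 6 5-hydroxy-4-[4-(4-hydroxyphenyl)butyl]-7-methoxy-2H-chromen-2-one
Conditions: MeI (1.05 equiv), K2CO3 (1.1 equiv), acetone, 23 °C
Reagents that add atoms: iodomethane, CI
Why: Williamson O-methylation with one equivalent of base should select the 7-hydroxyl, the most acidic and least hindered phenol (vinylogous acid of the lactone carbonyl), over the peri-hindered 5-hydroxyl and the far less acidic 4-alkylphenol.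

Step 4
Reactants: 6 5-hydroxy-4-[4-(4-hydroxyphenyl)butyl]-7-methoxy-2H-chromen-2-one
Product: 7 7-methoxy-5-(methoxymethoxy)-4-{4-[4-(methoxymethoxy)phenyl]butyl}-2H-chromen-2-one
Conditions: NaH, MOMCl, DMF, 0 → 23 °C
Reagents that add atoms: chloromethyl methyl ether (MOMCl), COCCl
Why: Williamson alkylation of the two remaining phenoxides by the reactive α-chloro ether should be complete, and the lactone is inert to NaH.

Step 5
Reactants: 7 7-methoxy-5-(methoxymethoxy)-4-{4-[4-(methoxymethoxy)phenyl]butyl}-2H-chromen-2-one; 8 1-bromo-4-(methoxymethoxy)benzene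
Product: 11 (Z)-3-[4-methoxy-2,6-bis(methoxymethoxy)phenyl]-1,7-bis[4-(methoxymethoxy)phenyl]hept-2-en-1-one, via 4-(methoxymethoxy)phenyllithium 9 (not isolated), via lithium phenoxide of the ring-opened enone 10 (not isolated)
Conditions: 8, n-BuLi, THF, −78 °C; add (1.05 equiv) to 7, THF, −78 → −20 °C; MOMCl, −20 → 0 °C
Reagents that add atoms: chloromethyl methyl ether (MOMCl), COCCl
Why: 1,2-Addition of the aryllithium to the lactone carbonyl and collapse of the lactolate should release the ring-A phenoxide, which MOMCl O-alkylates, so that the former ring bond fixes the alkene as Z (ring A cis to the carbonyl) and ring A becomes symmetric.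

Step 6
Reactants: 11 (Z)-3-[4-methoxy-2,6-bis(methoxymethoxy)phenyl]-1,7-bis[4-(methoxymethoxy)phenyl]hept-2-en-1-one
Product: 12 (Z)-3-[3-iodo-4-methoxy-2,6-bis(methoxymethoxy)phenyl]-1,7-bis[4-(methoxymethoxy)phenyl]hept-2-en-1-one
Conditions: NIS (1.05 equiv), MeCN, 0 → 23 °C, dark
Reagents that add atoms: N-iodosuccinimide, O=C1CCC(=O)N1I
Why: Electrophilic aromatic iodination should occur at one of the two equivalent positions of the trioxygenated ring A, the only ring nucleophilic enough for NIS without acid, and the iodide marks the later acyl position.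

Step 7
Reactants: 12 (Z)-3-[3-iodo-4-methoxy-2,6-bis(methoxymethoxy)phenyl]-1,7-bis[4-(methoxymethoxy)phenyl]hept-2-en-1-one
Product: 13 (1R,2Z)-3-[3-iodo-4-methoxy-2,6-bis(methoxymethoxy)phenyl]-1,7-bis[4-(methoxymethoxy)phenyl]hept-2-en-1-ol
Conditions: Me-CBS oxazaborolidine [1-methyl-3,3-diphenyltetrahydro-1H,3H-pyrrolo[1,2-c][1,3,2]oxazaborole] (20 mol %, of the appropriate handedness), BH3·SMe2, THF, −30 °C; MeOH, then NaHCO3 work-up
Reagents that add atoms: none
Why: Corey–Bakshi–Shibata reduction should deliver hydride 1,2 to the enone carbonyl, the C1 configuration being set by the oxazaborolidine, the enantiomer of which is chosen to give the (1R)-alcohol; the twisted Z-alkenyl arm bearing ring A is expected to act as the large group and the flat 4-alkoxyphenyl ring as the small one.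

Step 8
Reactants: 13 (1R,2Z)-3-[3-iodo-4-methoxy-2,6-bis(methoxymethoxy)phenyl]-1,7-bis[4-(methoxymethoxy)phenyl]hept-2-en-1-ol
Product: 16 2-iodo-1-methoxy-3,5-bis(methoxymethoxy)-4-{(1E,3R)-1,7-bis[4-(methoxymethoxy)phenyl]hept-1-en-3-yl}benzene, via allylic sulfonylhydrazine 14 (not isolated), via allylic diazene 15 (not isolated)
Conditions: 2-nitrobenzenesulfonohydrazide (NBSH), PPh3, DEAD, THF, −30 °C; then 23 °C
Reagents that add atoms: none
Why: Mitsunobu displacement of the C1 hydroxyl by the sulfonylhydrazide nitrogen with inversion gives the (1S)-hydrazine 14, which on warming loses 2-nitrobenzenesulfinic acid to the monoalkyl diazene 15, and this expels N2 through a concerted six-membered retro-ene transition state that delivers the N–H hydrogen to C3 on the face occupied by the C1–N bond while the alkene moves from C2=C3 to C1=C2. The closest known reaction type is the Myers reductive 1,3-transposition of allylic alcohols (allylic diazene rearrangement), a sigmatropic loss of dinitrogen. No ring is closed. The new C3 stereocentre is controlled by the C1 configuration together with the Z geometry of the C2=C3 alkene: allylic 1,3-strain against ring A, which is cis to C1, keeps the C1 hydrogen inside and the aryl group outside, so that the (1S)-diazene delivers hydrogen to the face that gives (3R), and the same conformation makes the new C1=C2 alkene E. The step needs clean SN2 substitution (no ionisation, no SN2' attack) at the doubly activated carbinol and hydrogen delivery to C3 only; the first is helped by the low temperature and by the hindered, twisted ring A at the far allyl terminus, and the second is imposed by the pericyclic mechanism.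

Step 9
Reactants: 16 2-iodo-1-methoxy-3,5-bis(methoxymethoxy)-4-{(1E,3R)-1,7-bis[4-(methoxymethoxy)phenyl]hept-1-en-3-yl}benzene
Product: 18 1-{3-[(1E,3R)-1,7-bis[4-(methoxymethoxy)phenyl]hept-1-en-3-yl]-6-methoxy-2,4-bis(methoxymethoxy)phenyl}ethan-1-one, via arylmagnesium chloride 17 (not isolated)
Conditions: i-PrMgCl·LiCl, THF, 0 → 23 °C; Ac2O, −20 → 23 °C; aq. NH4Cl
Reagents that add atoms: acetic anhydride, CC(=O)OC(C)=O
Why: Iodine–magnesium exchange, assisted by the two flanking alkoxy groups, should give an arylmagnesium that is acylated once by acetic anhydride and is not basic enough to remove the C3–H, so that the stereocentre is kept.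

Step 10
Reactants: 18 1-{3-[(1E,3R)-1,7-bis[4-(methoxymethoxy)phenyl]hept-1-en-3-yl]-6-methoxy-2,4-bis(methoxymethoxy)phenyl}ethan-1-one; 19 4-(methoxymethoxy)benzaldehyde
Product: 20 (E)-1-{3-[(1E,3R)-1,7-bis[4-(methoxymethoxy)phenyl]hept-1-en-3-yl]-6-methoxy-2,4-bis(methoxymethoxy)phenyl}-3-[4-(methoxymethoxy)phenyl]prop-2-en-1-one
Conditions: KOH, EtOH/H2O, 23 °C
Reagents that add atoms: none
Why: Claisen–Schmidt (crossed aldol) condensation should give the E-enone under thermodynamic control, hydroxide being far too weak a base for the C3–H and no free 2'-hydroxyl being present to close a flavanone.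

Step 11
Reactants: 20 (E)-1-{3-[(1E,3R)-1,7-bis[4-(methoxymethoxy)phenyl]hept-1-en-3-yl]-6-methoxy-2,4-bis(methoxymethoxy)phenyl}-3-[4-(methoxymethoxy)phenyl]prop-2-en-1-one
Product: 21 (E)-1-{2,4-dihydroxy-3-[(1E,3R)-1,7-bis(4-hydroxyphenyl)hept-1-en-3-yl]-6-methoxyphenyl}-3-(4-hydroxyphenyl)prop-2-en-1-one
Conditions: HCl (3 M aq.), MeOH, 23 °C
Reagents that add atoms: none
Why: Acid-catalysed acetal exchange with methanol should remove the five MOM groups as dimethoxymethane under conditions mild enough not to protonate the styrene or close the 2'-hydroxychalcone to a flavanone.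

**Compound list**

1 | 5-(4-hydroxyphenyl)pentanoic acid | OC(=O)CCCCc1ccc(O)cc1 | starting material
2 | 1-[5-(4-hydroxyphenyl)pentanoyl]-1H-imidazole (acyl imidazolide) | O=C(CCCCc1ccc(O)cc1)n1ccnc1 | intermediate (not isolated)
3 | ethyl 7-(4-hydroxyphenyl)-3-oxoheptanoate | CCOC(=O)CC(=O)CCCCc1ccc(O)cc1 | intermediate
4 | phloroglucinol (benzene-1,3,5-triol) | Oc1cc(O)cc(O)c1 | starting material
5 | 5,7-dihydroxy-4-[4-(4-hydroxyphenyl)butyl]-2H-chromen-2-one | O=c1cc(CCCCc2ccc(O)cc2)c2c(O)cc(O)cc2o1 | intermediate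
6 | 5-hydroxy-4-[4-(4-hydroxyphenyl)butyl]-7-methoxy-2H-chromen-2-one | O=c1cc(CCCCc2ccc(O)cc2)c2c(O)cc(OC)cc2o1 | intermediate
7 | 7-methoxy-5-(methoxymethoxy)-4-{4-[4-(methoxymethoxy)phenyl]butyl}-2H-chromen-2-one | O=c1cc(CCCCc2ccc(OCOC)cc2)c2c(OCOC)cc(OC)cc2o1 | intermediate
8 | 1-bromo-4-(methoxymethoxy)benzene | COCOc1ccc(Br)cc1 | starting material
9 | [4-(methoxymethoxy)phenyl]lithium | [Li]c1ccc(OCOC)cc1 | intermediate (not isolated)
10 | lithium 5-methoxy-3-(methoxymethoxy)-2-{(2Z)-1-oxo-1,7-bis[4-(methoxymethoxy)phenyl]hept-2-en-3-yl}phenolate | COCOc1ccc(cc1)C(=O)/C=C(/CCCCc1ccc(OCOC)cc1)c1c([O-])cc(OC)cc1OCOC.[Li+] | intermediate (not isolated)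
11 | (Z)-3-[4-methoxy-2,6-bis(methoxymethoxy)phenyl]-1,7-bis[4-(methoxymethoxy)phenyl]hept-2-en-1-one | COCOc1ccc(cc1)C(=O)/C=C(/CCCCc1ccc(OCOC)cc1)c1c(OCOC)cc(OC)cc1OCOC | intermediate
12 | (Z)-3-[3-iodo-4-methoxy-2,6-bis(methoxymethoxy)phenyl]-1,7-bis[4-(methoxymethoxy)phenyl]hept-2-en-1-one | COCOc1ccc(cc1)C(=O)/C=C(/CCCCc1ccc(OCOC)cc1)c1c(OCOC)cc(OC)c(I)c1OCOC | intermediate
13 | (1R,2Z)-3-[3-iodo-4-methoxy-2,6-bis(methoxymethoxy)phenyl]-1,7-bis[4-(methoxymethoxy)phenyl]hept-2-en-1-ol | COCOc1ccc(cc1)[C@H](O)/C=C(/CCCCc1ccc(OCOC)cc1)c1c(OCOC)cc(OC)c(I)c1OCOC | intermediate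
14 | N-{(1S,2Z)-3-[3-iodo-4-methoxy-2,6-bis(methoxymethoxy)phenyl]-1,7-bis[4-(methoxymethoxy)phenyl]hept-2-en-1-yl}-2-nitrobenzenesulfonohydrazide (alkylated at the sulfonylated nitrogen) | COCOc1ccc(cc1)[C@@H](N(N)S(=O)(=O)c1ccccc1[N+](=O)[O-])/C=C(/CCCCc1ccc(OCOC)cc1)c1c(OCOC)cc(OC)c(I)c1OCOC | intermediate (not isolated)
15 | {(1S,2Z)-3-[3-iodo-4-methoxy-2,6-bis(methoxymethoxy)phenyl]-1,7-bis[4-(methoxymethoxy)phenyl]hept-2-en-1-yl}diazene | COCOc1ccc(cc1)[C@@H](N=N)/C=C(/CCCCc1ccc(OCOC)cc1)c1c(OCOC)cc(OC)c(I)c1OCOC | intermediate (not isolated)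
16 | 2-iodo-1-methoxy-3,5-bis(methoxymethoxy)-4-{(1E,3R)-1,7-bis[4-(methoxymethoxy)phenyl]hept-1-en-3-yl}benzene | COc1cc(OCOC)c([C@@H](/C=C/c2ccc(OCOC)cc2)CCCCc2ccc(OCOC)cc2)c(OCOC)c1I | intermediate
17 | {3-[(1E,3R)-1,7-bis[4-(methoxymethoxy)phenyl]hept-1-en-3-yl]-6-methoxy-2,4-bis(methoxymethoxy)phenyl}magnesium chloride | COc1cc(OCOC)c([C@@H](/C=C/c2ccc(OCOC)cc2)CCCCc2ccc(OCOC)cc2)c(OCOC)c1[Mg]Cl | intermediate (not isolated)
18 | 1-{3-[(1E,3R)-1,7-bis[4-(methoxymethoxy)phenyl]hept-1-en-3-yl]-6-methoxy-2,4-bis(methoxymethoxy)phenyl}ethan-1-one | COc1cc(OCOC)c([C@@H](/C=C/c2ccc(OCOC)cc2)CCCCc2ccc(OCOC)cc2)c(OCOC)c1C(C)=O | intermediate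
19 | 4-(methoxymethoxy)benzaldehyde | COCOc1ccc(C=O)cc1 | starting material
20 | (E)-1-{3-[(1E,3R)-1,7-bis[4-(methoxymethoxy)phenyl]hept-1-en-3-yl]-6-methoxy-2,4-bis(methoxymethoxy)phenyl}-3-[4-(methoxymethoxy)phenyl]prop-2-en-1-one | COc1cc(OCOC)c([C@@H](/C=C/c2ccc(OCOC)cc2)CCCCc2ccc(OCOC)cc2)c(OCOC)c1C(=O)/C=C/c1ccc(OCOC)cc1 | intermediate
21 | (E)-1-{2,4-dihydroxy-3-[(1E,3R)-1,7-bis(4-hydroxyphenyl)hept-1-en-3-yl]-6-methoxyphenyl}-3-(4-hydroxyphenyl)prop-2-en-1-one | COc1cc(O)c([C@@H](/C=C/c2ccc(O)cc2)CCCCc2ccc(O)cc2)c(O)c1C(=O)/C=C/c1ccc(O)cc1 | target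

**Step count and risks**

Total steps: 11. Longest linear sequence: 11 (from 1).

Step 8 (key step). The oxyphosphonium of the benzylic and allylic carbinol may ionise, so that substitution runs in part by SN1 and the enantiomeric purity carried to C3 is eroded; the hindered carbinol may also react sluggishly. The fallback sets out from 12 and comes back at 16, and sets C3 by catalyst-controlled hydride addition instead of chirality transfer. Copper hydride conjugate reduction of the β,β-disubstituted enone (Cu(OAc)2·H2O, DTBM-SEGPHOS in the enantiomer that a model substrate shows to give the 3R centre, (EtO)2MeSiH, t-BuOH, toluene) should give the saturated ketone (3R)-3-[3-iodo-4-methoxy-2,6-bis(methoxymethoxy)phenyl]-1,7-bis[4-(methoxymethoxy)phenyl]heptan-1-one F1. NaBH4 in MeOH should then give the benzylic alcohol (3R)-3-[3-iodo-4-methoxy-2,6-bis(methoxymethoxy)phenyl]-1,7-bis[4-(methoxymethoxy)phenyl]heptan-1-ol F2 as a mixture of C1 epimers, and dehydration with Martin sulfurane (Ph2S[OC(CF3)2Ph]2, CH2Cl2) should give the E-styrene 16.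

Step 5. The aryllithium may add a second time to the ketone released when the lactolate collapses, may deprotonate the side-chain CH2 at C4 of the coumarin instead of adding, and the open phenoxide may isomerise from Z to E before it is trapped. The fallback sets out from 7 and comes back at 11, and divides the operation so that the acyl group is a chelating amide. MeNH(OMe)·HCl and i-PrMgCl (THF, −20 → 0 °C) should open the lactone, and MOMCl added to the same flask should trap the phenoxide as (Z)-N-methoxy-3-[4-methoxy-2,6-bis(methoxymethoxy)phenyl]-7-[4-(methoxymethoxy)phenyl]-N-methylhept-2-enamide F3. The aryllithium 9 (THF, −78 °C) then adds once through the stable chelated tetrahedral intermediate and gives 11 on work-up.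

Step 7. The ketone is flanked by two sp2 groups of similar size, so facial discrimination by the oxazaborolidine may be poor. The fallback sets out from 7 and comes back at 13, and makes the carbinol centre by C–C bond formation instead of hydride delivery.
- i-Bu2AlH (CH2Cl2, −78 °C) should reduce the lactone to the lactol 7-methoxy-5-(methoxymethoxy)-4-{4-[4-(methoxymethoxy)phenyl]butyl}-2H-chromen-2-ol F4.
- NaH and MOMCl (THF/DMF, 0 °C) should trap the open-chain phenoxide as (Z)-3-[4-methoxy-2,6-bis(methoxymethoxy)phenyl]-7-[4-(methoxymethoxy)phenyl]hept-2-enal F5.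
- NIS in MeCN should give (Z)-3-[3-iodo-4-methoxy-2,6-bis(methoxymethoxy)phenyl]-7-[4-(methoxymethoxy)phenyl]hept-2-enal F6.
- Catalytic asymmetric aryl transfer to the aldehyde (4-(methoxymethoxy)phenylboronic acid, Et2Zn, 2-piperidino-1,1,2-triphenylethanol in the enantiomer that gives the 1R carbinol, toluene, −10 °C) should give 13.

**Further compounds**

F1 | step 8 | (3R)-3-[3-iodo-4-methoxy-2,6-bis(methoxymethoxy)phenyl]-1,7-bis[4-(methoxymethoxy)phenyl]heptan-1-one | COc1cc(OCOC)c([C@@H](CC(=O)c2ccc(OCOC)cc2)CCCCc2ccc(OCOC)cc2)c(OCOC)c1I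
F2 | step 8 | (3R)-3-[3-iodo-4-methoxy-2,6-bis(methoxymethoxy)phenyl]-1,7-bis[4-(methoxymethoxy)phenyl]heptan-1-ol (C1 epimers) | COc1cc(OCOC)c([C@@H](CC(O)c2ccc(OCOC)cc2)CCCCc2ccc(OCOC)cc2)c(OCOC)c1I
F3 | step 5 | (Z)-N-methoxy-3-[4-methoxy-2,6-bis(methoxymethoxy)phenyl]-7-[4-(methoxymethoxy)phenyl]-N-methylhept-2-enamide | CON(C)C(=O)/C=C(/CCCCc1ccc(OCOC)cc1)c1c(OCOC)cc(OC)cc1OCOC
F4 | step 7 | 7-methoxy-5-(methoxymethoxy)-4-{4-[4-(methoxymethoxy)phenyl]butyl}-2H-chromen-2-ol (racemic) | OC1C=C(CCCCc2ccc(OCOC)cc2)c2c(OCOC)cc(OC)cc2O1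
F5 | step 7 | (Z)-3-[4-methoxy-2,6-bis(methoxymethoxy)phenyl]-7-[4-(methoxymethoxy)phenyl]hept-2-enal | O=C/C=C(/CCCCc1ccc(OCOC)cc1)c1c(OCOC)cc(OC)cc1OCOC
F6 | step 7 | (Z)-3-[3-iodo-4-methoxy-2,6-bis(methoxymethoxy)phenyl]-7-[4-(methoxymethoxy)phenyl]hept-2-enal | O=C/C=C(/CCCCc1ccc(OCOC)cc1)c1c(OCOC)cc(OC)c(I)c1OCOC
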